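**Retrosynthetic overview**
1. Target ⇐ removal of four MOM ethers ⇐ keto-aldehyde ⇐ stepwise oxidation of a 1,4-diol ⇐ LiAlH4 opening of a 3-aryl-phthalide, whose C3 becomes the benzophenone carbon and whose C1 becomes CHO.
2. Prenyl group ⇐ Negishi coupling at an aryl bromide that ring A carries from the start.
3. Chlorinated resorcinol ring B ⇐ SO2Cl2 monochlorination ⇐ dehydrogenation of a 2-substituted 5-methylcyclohexane-1,3-dione.
4. Key C–C bond (future ketone carbon to ring B) ⇐ intermolecular aldol addition–lactonisation of 5-methylcyclohexane-1,3-dione with a 3-hydroxyphthalide (a 2-formylbenzoic acid).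
5. Ring order: ring A is bought (3,5-dimethoxybenzaldehyde); the temporary lactone ring closes in steps 3–4; ring B is bought as the dione and aromatised in step 5; the lactone is opened in step 10.

Assumption: the target has no stereocentre, so no enantiocontrol is needed; stereocentres in intermediates are carried racemic and are all erased by step 12.

**Step 1**
Reactants: 1 3,5-dimethoxybenzaldehyde
Product: 2 2,6-dibromo-3,5-dimethoxybenzaldehyde
Conditions: NBS (2.2 equiv), MeCN, rt → 50 °C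
Reagents that add atoms: N-bromosuccinimide, O=C1CCC(=O)N1Br
Why: Electrophilic aromatic bromination goes para to one OMe and ortho to the other (C2 and C6), while C4 between the two OMe groups is shielded, as in the 4,6-dibromination of 1,3-dimethoxybenzene.

**Step 2**
Reactants: 2 2,6-dibromo-3,5-dimethoxybenzaldehyde
Product: 3 2-(2,6-dibromo-3,5-dimethoxyphenyl)-1,3-dioxolane
Conditions: ethylene glycol (5 equiv), TsOH·H2O (5 mol %), toluene, reflux, Dean–Stark
Reagents that add atoms: ethylene glycol, OCCO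
Why: Acid-catalysed acetalisation with azeotropic water removal masks the aldehyde for the organolithium step.

**Step 3**
Reactants: 3 2-(2,6-dibromo-3,5-dimethoxyphenyl)-1,3-dioxolane
Product: 6 4-bromo-3-hydroxy-5,7-dimethoxy-2-benzofuran-1(3H)-one (racemic lactol), via aryllithium 4 (not isolated), via lithium carboxylate 5 (not isolated)
Conditions: n-BuLi (1.05 equiv), THF, −78 °C; CO2 (g), −78 °C → rt; 2 M HCl, THF, 40 °C
Reagents that add atoms: carbon dioxide, O=C=O; water, O
Why: Bromine–lithium exchange with one equivalent of n-BuLi stops at the monolithium species, carboxylation gives the benzoate, and acid hydrolysis of the dioxolane lets the 2-formylbenzoic acid close to its ring tautomer, the 3-hydroxyphthalide.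

**Step 4**
Reactants: 6 4-bromo-3-hydroxy-5,7-dimethoxy-2-benzofuran-1(3H)-one; 7 5-methylcyclohexane-1,3-dione
Product: 9 4-bromo-3-(2-hydroxy-4-methyl-6-oxocyclohex-1-en-1-yl)-5,7-dimethoxy-2-benzofuran-1(3H)-one (racemic), via aldol adduct 8 (not isolated)
Conditions: DBU (0.2 equiv), MeCN, rt → 60 °C; 1 M HCl work-up
Reagents that add atoms: none
Why: Intermolecular aldol (Knoevenagel-type) addition of the dione enolate, which can react only at C2, to the formyl group of the ring-opened 2-formylbenzoate is followed by lactonisation of the ortho-carboxylate onto the aldol carbon, which stops a second dione from adding; the new stereocentre forms racemic and is oxidised away in step 12.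

**Step 5**
Reactants: 9 4-bromo-3-(2-hydroxy-4-methyl-6-oxocyclohex-1-en-1-yl)-5,7-dimethoxy-2-benzofuran-1(3H)-one
Product: 10 4-bromo-3-(2,6-dihydroxy-4-methylphenyl)-5,7-dimethoxy-2-benzofuran-1(3H)-one (racemic)
Conditions: Hg(OAc)2 (2.5 equiv), NaOAc, AcOH, reflux
Reagents that add atoms: none
Why: Mercuric acetate dehydrogenation of the enolised 2-substituted cyclohexane-1,3-dione (α-mercuration, elimination, tautomerisation) gives the resorcinol, and the aryl bromide, methyl ethers and lactone are inert to it.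

**Step 6**
Reactants: 10 4-bromo-3-(2,6-dihydroxy-4-methylphenyl)-5,7-dimethoxy-2-benzofuran-1(3H)-one
Product: 11 4-bromo-3-(3-chloro-2,6-dihydroxy-4-methylphenyl)-5,7-dimethoxy-2-benzofuran-1(3H)-one (racemic)
Conditions: SO2Cl2 (1.0 equiv), Et2O, 0 °C
Reagents that add atoms: sulfuryl chloride, O=S(=O)(Cl)Cl
Why: Electrophilic aromatic chlorination with one equivalent goes to the free resorcinol ring (ortho to one OH, para to the other; the two such positions are equivalent) much faster than to the ether-protected, lactone-deactivated ring A.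

**Step 7**
Reactants: 11 4-bromo-3-(3-chloro-2,6-dihydroxy-4-methylphenyl)-5,7-dimethoxy-2-benzofuran-1(3H)-one
Product: 12 4-bromo-3-(3-chloro-2,6-dihydroxy-4-methylphenyl)-5,7-dihydroxy-2-benzofuran-1(3H)-one (racemic)
Conditions: BBr3 (6 equiv), CH2Cl2, −78 °C → rt; H2O
Reagents that add atoms: none
Why: BBr3 ether cleavage removes both methyl ethers before the acid-sensitive prenyl group is present, and the phthalide and aryl halides tolerate it.

**Step 8**
Reactants: 12 4-bromo-3-(3-chloro-2,6-dihydroxy-4-methylphenyl)-5,7-dihydroxy-2-benzofuran-1(3H)-one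
Product: 13 4-bromo-3-[3-chloro-2,6-bis(methoxymethoxy)-4-methylphenyl]-5,7-bis(methoxymethoxy)-2-benzofuran-1(3H)-one (racemic)
Conditions: MOMCl (8 equiv), i-Pr2NEt (10 equiv), DMF, 0 °C → rt
Reagents that add atoms: chloromethyl methyl ether, COCCl
Why: O-Alkylation of all four phenols gives acetal protecting groups that survive the organozinc, hydride, fluoride and periodinane steps and leave under mild acid at the end.

**Step 9**
Reactants: 13 4-bromo-3-[3-chloro-2,6-bis(methoxymethoxy)-4-methylphenyl]-5,7-bis(methoxymethoxy)-2-benzofuran-1(3H)-one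
Product: 14 3-[3-chloro-2,6-bis(methoxymethoxy)-4-methylphenyl]-5,7-bis(methoxymethoxy)-4-(3-methylbut-2-en-1-yl)-2-benzofuran-1(3H)-one (racemic)
Conditions: prenylZnBr (1.5 equiv; from prenyl bromide, Zn, LiCl, THF), Pd(OAc)2 (3 mol %), CPhos (6 mol %), THF, rt
Reagents that add atoms: (3-methylbut-2-en-1-yl)zinc bromide, CC(C)=CC[Zn]Br
Why: Pd-catalysed Negishi cross-coupling with a bulky biarylphosphine gives the linear (α) prenyl arene; the lactone is inert to the allylzinc at rt and the C–Br bond reacts ahead of the stronger, more hindered C–Cl bond.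

**Step 10**
Reactants: 14 3-[3-chloro-2,6-bis(methoxymethoxy)-4-methylphenyl]-5,7-bis(methoxymethoxy)-4-(3-methylbut-2-en-1-yl)-2-benzofuran-1(3H)-one
Product: 15 [3-chloro-2,6-bis(methoxymethoxy)-4-methylphenyl][2-(hydroxymethyl)-3,5-bis(methoxymethoxy)-6-(3-methylbut-2-en-1-yl)phenyl]methanol (racemic)
Conditions: LiAlH4 (2 equiv), THF, 0 °C → rt; Rochelle salt work-up (no acid)
Reagents that add atoms: none
Why: Hydride reduction opens the lactone to the 1,4-diol, turning the former carboxyl carbon into the CH2OH that becomes the aldehyde.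

**Step 11**
Reactants: 15 [3-chloro-2,6-bis(methoxymethoxy)-4-methylphenyl][2-(hydroxymethyl)-3,5-bis(methoxymethoxy)-6-(3-methylbut-2-en-1-yl)phenyl]methanol
Product: 16 {2-[(tert-butyldimethylsilyloxy)methyl]-3,5-bis(methoxymethoxy)-6-(3-methylbut-2-en-1-yl)phenyl}[3-chloro-2,6-bis(methoxymethoxy)-4-methylphenyl]methanol (racemic)
Conditions: TBSCl (1.2 equiv), imidazole (2.5 equiv), DMF, 0 °C → rt
Reagents that add atoms: tert-butyldimethylsilyl chloride, CC(C)(C)[Si](C)(C)Cl
Why: Silylation picks the primary benzylic alcohol because the secondary diaryl carbinol is flanked by four ortho substituents.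

**Step 12**
Reactants: 16 {2-[(tert-butyldimethylsilyloxy)methyl]-3,5-bis(methoxymethoxy)-6-(3-methylbut-2-en-1-yl)phenyl}[3-chloro-2,6-bis(methoxymethoxy)-4-methylphenyl]methanol
Product: 17 {2-[(tert-butyldimethylsilyloxy)methyl]-3,5-bis(methoxymethoxy)-6-(3-methylbut-2-en-1-yl)phenyl}[3-chloro-2,6-bis(methoxymethoxy)-4-methylphenyl]methanone
Conditions: Dess–Martin periodinane (2 equiv), NaHCO3, CH2Cl2, rt
Reagents that add atoms: none
Why: Dess–Martin oxidation converts the diaryl carbinol to the benzophenone and removes the last stereocentre; with the primary alcohol silylated no lactol or lactone can form.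

**Step 13**
Reactants: 17 {2-[(tert-butyldimethylsilyloxy)methyl]-3,5-bis(methoxymethoxy)-6-(3-methylbut-2-en-1-yl)phenyl}[3-chloro-2,6-bis(methoxymethoxy)-4-methylphenyl]methanone
Product: 18 [3-chloro-2,6-bis(methoxymethoxy)-4-methylphenyl][2-(hydroxymethyl)-3,5-bis(methoxymethoxy)-6-(3-methylbut-2-en-1-yl)phenyl]methanone
Conditions: HF·pyridine, pyridine, THF, 0 °C → rt
Reagents that add atoms: none
Why: Buffered fluoride desilylation frees the primary alcohol without touching the MOM ethers.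

**Step 14**
Reactants: 18 [3-chloro-2,6-bis(methoxymethoxy)-4-methylphenyl][2-(hydroxymethyl)-3,5-bis(methoxymethoxy)-6-(3-methylbut-2-en-1-yl)phenyl]methanone
Product: 19 2-[3-chloro-2,6-bis(methoxymethoxy)-4-methylbenzoyl]-4,6-bis(methoxymethoxy)-3-(3-methylbut-2-en-1-yl)benzaldehyde
Conditions: Dess–Martin periodinane (1.5 equiv), NaHCO3, CH2Cl2, 0 °C → rt
Reagents that add atoms: none
Why: Dess–Martin oxidation of the benzylic primary alcohol gives the aldehyde under buffered, non-acidic conditions that spare the MOM ethers and the prenyl alkene.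

**Step 15**
Reactants: 19 2-[3-chloro-2,6-bis(methoxymethoxy)-4-methylbenzoyl]-4,6-bis(methoxymethoxy)-3-(3-methylbut-2-en-1-yl)benzaldehyde
Product: 20 2-(3-chloro-2,6-dihydroxy-4-methylbenzoyl)-4,6-dihydroxy-3-(3-methylbut-2-en-1-yl)benzaldehyde (pestalone E)
Conditions: 3 M aq. HCl (cat.), MeOH/THF, rt; neutral work-up without base or ammonia
Reagents that add atoms: none
Why: Acid-catalysed acetal exchange with methanol removes the four MOM groups (three are activated by an ortho carbonyl) at rt, where the prenyl group does not cyclise onto the neighbouring phenol and the base-sensitive keto-aldehyde never meets base.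

**Compound list**
1 | 3,5-dimethoxybenzaldehyde | COc1cc(C=O)cc(OC)c1 | starting material
2 | 2,6-dibromo-3,5-dimethoxybenzaldehyde | COc1cc(OC)c(Br)c(C=O)c1Br | intermediate
3 | 2-(2,6-dibromo-3,5-dimethoxyphenyl)-1,3-dioxolane | COc1cc(OC)c(Br)c(C2OCCO2)c1Br | intermediate
4 | [3-bromo-2-(1,3-dioxolan-2-yl)-4,6-dimethoxyphenyl]lithium | [Li]c1c(OC)cc(OC)c(Br)c1C1OCCO1 | intermediate (not isolated)
5 | lithium 3-bromo-2-(1,3-dioxolan-2-yl)-4,6-dimethoxybenzoate | [Li+].[O-]C(=O)c1c(OC)cc(OC)c(Br)c1C1OCCO1 | intermediate (not isolated)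
6 | 4-bromo-3-hydroxy-5,7-dimethoxy-2-benzofuran-1(3H)-one (racemic; ring tautomer of 3-bromo-2-formyl-4,6-dimethoxybenzoic acid) | O=C1OC(O)c2c1c(OC)cc(OC)c2Br | intermediate
7 | 5-methylcyclohexane-1,3-dione | CC1CC(=O)CC(=O)C1 | starting material
8 | 3-bromo-2-[hydroxy(2-hydroxy-4-methyl-6-oxocyclohex-1-en-1-yl)methyl]-4,6-dimethoxybenzoic acid (racemic) | OC(=O)c1c(OC)cc(OC)c(Br)c1C(O)C1=C(O)CC(C)CC1=O | intermediate (not isolated)
9 | 4-bromo-3-(2-hydroxy-4-methyl-6-oxocyclohex-1-en-1-yl)-5,7-dimethoxy-2-benzofuran-1(3H)-one (racemic) | O=C1OC(C3=C(O)CC(C)CC3=O)c2c1c(OC)cc(OC)c2Br | intermediate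
10 | 4-bromo-3-(2,6-dihydroxy-4-methylphenyl)-5,7-dimethoxy-2-benzofuran-1(3H)-one (racemic) | O=C1OC(c3c(O)cc(C)cc3O)c2c1c(OC)cc(OC)c2Br | intermediate
11 | 4-bromo-3-(3-chloro-2,6-dihydroxy-4-methylphenyl)-5,7-dimethoxy-2-benzofuran-1(3H)-one (racemic) | O=C1OC(c3c(O)cc(C)c(Cl)c3O)c2c1c(OC)cc(OC)c2Br | intermediate
12 | 4-bromo-3-(3-chloro-2,6-dihydroxy-4-methylphenyl)-5,7-dihydroxy-2-benzofuran-1(3H)-one (racemic) | O=C1OC(c3c(O)cc(C)c(Cl)c3O)c2c1c(O)cc(O)c2Br | intermediate
13 | 4-bromo-3-[3-chloro-2,6-bis(methoxymethoxy)-4-methylphenyl]-5,7-bis(methoxymethoxy)-2-benzofuran-1(3H)-one (racemic) | O=C1OC(c3c(OCOC)cc(C)c(Cl)c3OCOC)c2c1c(OCOC)cc(OCOC)c2Br | intermediate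
14 | 3-[3-chloro-2,6-bis(methoxymethoxy)-4-methylphenyl]-5,7-bis(methoxymethoxy)-4-(3-methylbut-2-en-1-yl)-2-benzofuran-1(3H)-one (racemic) | O=C1OC(c3c(OCOC)cc(C)c(Cl)c3OCOC)c2c1c(OCOC)cc(OCOC)c2CC=C(C)C | intermediate
15 | [3-chloro-2,6-bis(methoxymethoxy)-4-methylphenyl][2-(hydroxymethyl)-3,5-bis(methoxymethoxy)-6-(3-methylbut-2-en-1-yl)phenyl]methanol (racemic) | OCc1c(OCOC)cc(OCOC)c(CC=C(C)C)c1C(O)c1c(OCOC)cc(C)c(Cl)c1OCOC | intermediate
16 | {2-[(tert-butyldimethylsilyloxy)methyl]-3,5-bis(methoxymethoxy)-6-(3-methylbut-2-en-1-yl)phenyl}[3-chloro-2,6-bis(methoxymethoxy)-4-methylphenyl]methanol (racemic) | CC(C)(C)[Si](C)(C)OCc1c(OCOC)cc(OCOC)c(CC=C(C)C)c1C(O)c1c(OCOC)cc(C)c(Cl)c1OCOC | intermediate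
17 | {2-[(tert-butyldimethylsilyloxy)methyl]-3,5-bis(methoxymethoxy)-6-(3-methylbut-2-en-1-yl)phenyl}[3-chloro-2,6-bis(methoxymethoxy)-4-methylphenyl]methanone | CC(C)(C)[Si](C)(C)OCc1c(OCOC)cc(OCOC)c(CC=C(C)C)c1C(=O)c1c(OCOC)cc(C)c(Cl)c1OCOC | intermediate
18 | [3-chloro-2,6-bis(methoxymethoxy)-4-methylphenyl][2-(hydroxymethyl)-3,5-bis(methoxymethoxy)-6-(3-methylbut-2-en-1-yl)phenyl]methanone | OCc1c(OCOC)cc(OCOC)c(CC=C(C)C)c1C(=O)c1c(OCOC)cc(C)c(Cl)c1OCOC | intermediate
19 | 2-[3-chloro-2,6-bis(methoxymethoxy)-4-methylbenzoyl]-4,6-bis(methoxymethoxy)-3-(3-methylbut-2-en-1-yl)benzaldehyde | O=Cc1c(OCOC)cc(OCOC)c(CC=C(C)C)c1C(=O)c1c(OCOC)cc(C)c(Cl)c1OCOC | intermediate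
20 | 2-(3-chloro-2,6-dihydroxy-4-methylbenzoyl)-4,6-dihydroxy-3-(3-methylbut-2-en-1-yl)benzaldehyde (pestalone E) | CC(C)=CCc1c(O)cc(O)c(C=O)c1C(=O)c1c(O)cc(C)c(Cl)c1O | target

**Totals**
Total step count: 15. Longest linear sequence: 15 steps (1 → 20); compound 7 is bought.

**Steps most likely to fail**

Step 9 (prenylation). The bromide is flanked by an OMOM group and the ring-fusion carbon, so oxidative addition may be slow, and branched or reduced by-products are possible. The fallback sets out from 13 and comes back at 14. Stille coupling of 13 with allyltributylstannane (Pd(PPh3)4, CsF, DMF, 90 °C) gives 4-allyl-3-[3-chloro-2,6-bis(methoxymethoxy)-4-methylphenyl]-5,7-bis(methoxymethoxy)-2-benzofuran-1(3H)-one F5. Olefin cross-metathesis of this with 2-methyl-2-butene (Grubbs II, CH2Cl2, 40 °C) then builds the trisubstituted alkene and gives 14.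

Step 5 (aromatisation). Hg(OAc)2 may mercurate the electron-rich rings or stop short of full dehydrogenation. The fallback sets out from 9 and comes back at 10. TMSOTf/Et3N (CH2Cl2, 0 °C) converts 9 to the bis-silyl dienol ether 4-bromo-5,7-dimethoxy-3-[4-methyl-2,6-bis(trimethylsilyloxy)cyclohexa-1,5-dien-1-yl]-2-benzofuran-1(3H)-one F3. DDQ (1.1 equiv, benzene, rt) abstracts hydride from this diene to give the aromatic 4-bromo-5,7-dimethoxy-3-[4-methyl-2,6-bis(trimethylsilyloxy)phenyl]-2-benzofuran-1(3H)-one F4. Dilute HCl in MeOH at rt removes the silyl groups to give 10.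

Step 4 (key aldol–lactonisation). The formyl carbon is electron-rich and sits between Br and the carboxylate, so addition of the dione or closure of the lactone may be slow. The fallback sets out from 6 and 7 and comes back at 9. Compound 6 is acetylated (Ac2O, pyridine, DMAP) to 3-acetoxy-4-bromo-5,7-dimethoxy-2-benzofuran-1(3H)-one F1. Compound 7 is O-silylated (TMSCl, Et3N) to 5-methyl-3-(trimethylsilyloxy)cyclohex-2-en-1-one F2. TMSOTf (cat., CH2Cl2, −78 → 0 °C) ionises F1 to the acyloxycarbenium ion, which F2 attacks through its α-carbon in a Mukaiyama-type aldol addition to give 9 directly.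

**Further compounds**
F1 | step 4 | 3-acetoxy-4-bromo-5,7-dimethoxy-2-benzofuran-1(3H)-one (racemic) | CC(=O)OC1OC(=O)c2c1c(Br)c(OC)cc2OC
F2 | step 4 | 5-methyl-3-(trimethylsilyloxy)cyclohex-2-en-1-one (racemic) | CC1CC(=O)C=C(O[Si](C)(C)C)C1
F3 | step 5 | 4-bromo-5,7-dimethoxy-3-[4-methyl-2,6-bis(trimethylsilyloxy)cyclohexa-1,5-dien-1-yl]-2-benzofuran-1(3H)-one (stereoisomer mixture) | C[Si](C)(C)OC1=C(C2OC(=O)c3c2c(Br)c(OC)cc3OC)C(O[Si](C)(C)C)=CC(C)C1
F4 | step 5 | 4-bromo-5,7-dimethoxy-3-[4-methyl-2,6-bis(trimethylsilyloxy)phenyl]-2-benzofuran-1(3H)-one (racemic) | C[Si](C)(C)Oc1cc(C)cc(O[Si](C)(C)C)c1C1OC(=O)c2c1c(Br)c(OC)cc2OC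
F5 | step 9 | 4-allyl-3-[3-chloro-2,6-bis(methoxymethoxy)-4-methylphenyl]-5,7-bis(methoxymethoxy)-2-benzofuran-1(3H)-one (racemic) | O=C1OC(c3c(OCOC)cc(C)c(Cl)c3OCOC)c2c1c(OCOC)cc(OCOC)c2CC=C
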